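Labdane numbering is used: ring A = C1–C5 and C10; ring B = C5–C10; C17 = carboxyl carbon on C8; side chain = C11–C16; the β face is the face of the C10 methyl.
Retrosynthesis: the O15 formate and the C17 ester are adjusted last. Ring B is cut at C6–C7 to a monocyclic 1,5-diene (exocyclic C5=C6 methylene plus a C7Br2=C8 acrylate). C7=C8 is then cut to an α-keto ester, C9–C10 by a [3,3] shift to an allyl vinyl ether, C8=C9 by olefination, and O–C8 by O–H insertion.
Forward: C9 and C11–C16 come from (S)-citronellol 1, ring A with C6 from β-cyclocitral 5, C8/C17 from phosphonoacetate 7, and C7 from CBr4. The pieces are joined in steps 5 and 6, C9–C10 is made in step 7, and ring B closes last in step 9.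
Enabling feature: C5 stands between the quaternary C4 and C10. A C5=C6 methylene therefore has only its C6 terminus open, has no allylic hydrogen, and lies 1,6 to C7, so a C7 vinyl radical can only close ring B through C6. The tertiary C5 radical that results has its β face covered by the axial methyls on C4 and C10.
Stereochemistry: C13 comes from 1. C9 and C10 are set together in the chair Claisen transition state of the (E)-vinyl ether, whose six atoms C9–C8–O–C6–C5–C10 are ring B with O in place of C7; absolute control comes from a chiral copper bis(oxazoline) catalyst. C5 is set by α-face hydrogen-atom transfer in the key step.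

Key step: step 9

Assumption: tBu-box = 2,2'-(propane-2,2-diyl)bis[(4S)-4-tert-butyl-4,5-dihydro-1,3-oxazole]. The sense of induction in step 7 is taken from the square-planar chelate model of its divalent copper complex; should it prove opposite, the equally available (R,R)-ligand is used and nothing else changes.

Step 1
Reactants: 1 (S)-citronellol [(3S)-3,7-dimethyloct-6-en-1-ol]
Product: 2 (S)-citronellyl tert-butyldimethylsilyl ether
Conditions: TBSCl, imidazole, CH2Cl2, 0 °C to rt
Reagents that add atoms: tert-butyldimethylsilyl chloride, CC(C)(C)[Si](C)(C)Cl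
Why: Imidazole-promoted silylation of a primary alcohol masks O15 through the basic, Lewis-acidic and radical steps, while C13 is carried over unchanged from the chiral pool.

Step 2
Reactants: 2 (S)-citronellyl tert-butyldimethylsilyl ether
Product: 4 (4S)-6-[(tert-butyldimethylsilyl)oxy]-4-methylhexanal, via ozonide 3 (not isolated)
Conditions: O3, CH2Cl2, −78 °C; then Me2S, −78 °C to rt
Reagents that add atoms: ozone, [O-][O+]=O
Why: Criegee ozonolysis with reductive work-up cleaves the only C=C bond, removes the isopropylidene carbons as acetone and leaves C9 as the aldehyde, with the remote C13 centre untouched.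

Step 3
Reactants: 5 β-cyclocitral (2,6,6-trimethylcyclohex-1-ene-1-carbaldehyde)
Product: 6 β-cyclogeraniol [(2,6,6-trimethylcyclohex-1-en-1-yl)methanol]
Conditions: NaBH4, MeOH, 0 °C
Reagents that add atoms: none
Why: Borohydride 1,2-reduction of a hindered enal, whose tetrasubstituted C5=C10 bond is too crowded for conjugate hydride addition, gives the allylic alcohol that carries C6.

Step 4
Reactants: 7 methyl 2-[bis(2,2,2-trifluoroethoxy)phosphoryl]acetate
Product: 8 methyl 2-[bis(2,2,2-trifluoroethoxy)phosphoryl]-2-diazoacetate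
Conditions: 4-AcNHC6H4SO2N3, DBU, MeCN, 0 °C to rt
Reagents that add atoms: 4-acetamidobenzenesulfonyl azide, CC(=O)Nc1ccc(cc1)S(=O)(=O)N=[N+]=[N-]
Why: Regitz diazo transfer works on the doubly activated methylene group, which is acidic enough for an amidine base that leaves the trifluoroethyl phosphonate esters intact.

Step 5
Reactants: 6 β-cyclogeraniol; 8 methyl 2-[bis(2,2,2-trifluoroethoxy)phosphoryl]-2-diazoacetate
Product: 9 methyl 2-[bis(2,2,2-trifluoroethoxy)phosphoryl]-2-[(2,6,6-trimethylcyclohex-1-en-1-yl)methoxy]acetate (racemic)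
Conditions: Rh2(OAc)4 (1 mol%), PhMe, 80 °C, slow addition of 8
Reagents that add atoms: none
Why: Rhodium-carbenoid O–H insertion (oxonium ylide formation and proton shift) forms the O–C8 bond faster than the tetrasubstituted alkene can be cyclopropanated, and the new centre at C8 is racemic but is erased in step 6.

Step 6
Reactants: 9 methyl 2-[bis(2,2,2-trifluoroethoxy)phosphoryl]-2-[(2,6,6-trimethylcyclohex-1-en-1-yl)methoxy]acetate; 4 (4S)-6-[(tert-butyldimethylsilyl)oxy]-4-methylhexanal
Product: 10 methyl (2E,6S)-8-[(tert-butyldimethylsilyl)oxy]-6-methyl-2-[(2,6,6-trimethylcyclohex-1-en-1-yl)methoxy]oct-2-enoate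
Conditions: KN(SiMe3)2, 18-crown-6, THF, −78 °C; then 4
Reagents that add atoms: none
Why: In the Still–Gennari variant of the Horner–Wadsworth–Emmons olefination the electron-poor phosphonate and the dissociated potassium counter-ion make the kinetic addition product-determining, so C11 should end up cis to the ester and trans to oxygen, which is the (E)-vinyl ether needed in step 7, and any (Z)-isomer is removed by chromatography.

Step 7
Reactants: 10 methyl (2E,6S)-8-[(tert-butyldimethylsilyl)oxy]-6-methyl-2-[(2,6,6-trimethylcyclohex-1-en-1-yl)methoxy]oct-2-enoate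
Product: 11 methyl (3R,6S)-8-[(tert-butyldimethylsilyl)oxy]-6-methyl-2-oxo-3-[(1R)-1,3,3-trimethyl-2-methylidenecyclohexyl]octanoate
Conditions: [Cu((S,S)-tBu-box)(H2O)2](SbF6)2 (10 mol%), 4 Å MS, CH2Cl2, rt
Reagents that add atoms: none
Why: In this catalytic asymmetric Gosteli–Claisen rearrangement copper chelates the ether oxygen and the ester carbonyl, the tert-butyl groups leave one face of C8=C9 open to the allyl part, and the chair transition state (C11 and C1 pseudo-equatorial, C10 methyl pseudo-axial) sets C9 and C10 together in the relation of the later ring B chair, while the C5=C6 methylene that emerges has no allylic hydrogen and so cannot enter a follow-up carbonyl-ene reaction with the keto ester.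

Step 8
Reactants: 11 methyl (3R,6S)-8-[(tert-butyldimethylsilyl)oxy]-6-methyl-2-oxo-3-[(1R)-1,3,3-trimethyl-2-methylidenecyclohexyl]octanoate
Product: 12 methyl (3R,6S)-8-[(tert-butyldimethylsilyl)oxy]-2-(dibromomethylidene)-6-methyl-3-[(1R)-1,3,3-trimethyl-2-methylidenecyclohexyl]octanoate
Conditions: PPh3, CBr4, Zn, CH2Cl2, rt (ylide preformed); then 11, 0 °C to rt
Reagents that add atoms: carbon tetrabromide, BrC(Br)(Br)Br
Why: Ramirez dibromomethylenation (the first stage of the Corey–Fuchs sequence), known for α-keto esters, brings in C7 under non-basic conditions so that the enolisable C9 centre is not epimerised, and zinc takes up the bromine that would otherwise give Ph3PBr2 and endanger the silyl ether.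

Step 9
Reactants: 12 methyl (3R,6S)-8-[(tert-butyldimethylsilyl)oxy]-2-(dibromomethylidene)-6-methyl-3-[(1R)-1,3,3-trimethyl-2-methylidenecyclohexyl]octanoate
Product: 14 methyl (1R,4aS,8aS)-1-[(3S)-5-[(tert-butyldimethylsilyl)oxy]-3-methylpentyl]-5,5,8a-trimethyl-1,4,4a,5,6,7,8,8a-octahydronaphthalene-2-carboxylate, via bicyclic 7-bromide 13 (not isolated)
Conditions: (Me3Si)3SiH (2.5 equiv, syringe pump), AIBN, PhMe, 85 °C, 0.005 M
Reagents that add atoms: none
Why: The silyl radical abstracts one bromine of 12 to give a bent, rapidly inverting α-bromovinyl σ-radical at C7, which adds to the CH2 terminus C6 of the exocyclic C5=C6 bond; the tertiary C5 radical takes hydrogen from the silane, and a second abstraction and hydrogen-transfer cycle removes the remaining vinylic bromine of 13, so the C7=C8–CO2Me unit of the target is left in place. The closest known reaction type is the tin- or silicon-hydride-mediated vinyl radical cyclisation of bromoalkenes, including its 6-endo variant on 1,1-disubstituted alkenes. Ring B closes in the 6-endo-trig mode. The one new stereocentre, C5, is set by hydrogen-atom delivery to the α face of the ring-fusion radical, because the β face is screened by the axial C10 methyl and the axial C4 methyl, which gives the trans-decalin. Selectivity for 6-endo over 5-exo closure is secured by C5 lying between the quaternary C4 and C10, and any 5-exo radical would be a homoallyl radical that returns through the ester-stabilised cyclopropylcarbinyl radical to the same tertiary C5 radical. Vinyl geometry needs no control since both bromines lead to interconverting radicals, and slow silane addition at high dilution keeps premature reduction and 1,5-hydrogen transfer behind cyclisation.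

Step 10
Reactants: 14 methyl (1R,4aS,8aS)-1-[(3S)-5-[(tert-butyldimethylsilyl)oxy]-3-methylpentyl]-5,5,8a-trimethyl-1,4,4a,5,6,7,8,8a-octahydronaphthalene-2-carboxylate
Product: 15 (1R,4aS,8aS)-1-[(3S)-5-[(tert-butyldimethylsilyl)oxy]-3-methylpentyl]-5,5,8a-trimethyl-1,4,4a,5,6,7,8,8a-octahydronaphthalene-2-carboxylic acid
Conditions: LiOH, THF–MeOH–H2O, 60 °C; then aq. HCl to pH 3
Reagents that add atoms: lithium hydroxide, [Li+].[OH-]
Why: Saponification of the conjugated, α-branched methyl ester needs heat but has no competing site, since C9 is not acidified by the cross-conjugated ester and the primary silyl ether tolerates hydroxide.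

Step 11
Reactants: 15 (1R,4aS,8aS)-1-[(3S)-5-[(tert-butyldimethylsilyl)oxy]-3-methylpentyl]-5,5,8a-trimethyl-1,4,4a,5,6,7,8,8a-octahydronaphthalene-2-carboxylic acid
Product: 17 (1R,4aS,8aS)-1-[(3S)-5-(formyloxy)-3-methylpentyl]-5,5,8a-trimethyl-1,4,4a,5,6,7,8,8a-octahydronaphthalene-2-carboxylic acid, via hydroxy acid 16 (not isolated)
Conditions: HCO2H (98%), 40 °C
Reagents that add atoms: formic acid, O=CO
Why: Acidolysis of the primary silyl ether followed by Fischer esterification in the large excess of formic acid converts O15 into the formate in one operation, while the carboxylic acid and the electron-poor C7=C8 bond are inert to formic acid.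

Compound list
1 | (S)-citronellol | C[C@H](CCO)CCC=C(C)C | starting material
2 | (S)-citronellyl tert-butyldimethylsilyl ether | C[C@H](CCO[Si](C)(C)C(C)(C)C)CCC=C(C)C | intermediate
3 | ozonide of 2 (3,3-dimethyl-5-alkyl-1,2,4-trioxolane) | C[C@H](CCO[Si](C)(C)C(C)(C)C)CCC1OOC(C)(C)O1 | intermediate
4 | (4S)-6-[(tert-butyldimethylsilyl)oxy]-4-methylhexanal | C[C@H](CCO[Si](C)(C)C(C)(C)C)CCC=O | intermediate
5 | β-cyclocitral | CC1=C(C=O)C(C)(C)CCC1 | starting material
6 | β-cyclogeraniol | CC1=C(CO)C(C)(C)CCC1 | intermediate
7 | methyl 2-[bis(2,2,2-trifluoroethoxy)phosphoryl]acetate | COC(=O)CP(=O)(OCC(F)(F)F)OCC(F)(F)F | starting material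
8 | methyl 2-[bis(2,2,2-trifluoroethoxy)phosphoryl]-2-diazoacetate | COC(=O)C(=[N+]=[N-])P(=O)(OCC(F)(F)F)OCC(F)(F)F | intermediate
9 | methyl 2-[bis(2,2,2-trifluoroethoxy)phosphoryl]-2-[(2,6,6-trimethylcyclohex-1-en-1-yl)methoxy]acetate (racemic) | COC(=O)C(OCC1=C(C)CCCC1(C)C)P(=O)(OCC(F)(F)F)OCC(F)(F)F | intermediate
10 | (E)-allyl vinyl ether, methyl (2E,6S)-8-[(tert-butyldimethylsilyl)oxy]-6-methyl-2-[(2,6,6-trimethylcyclohex-1-en-1-yl)methoxy]oct-2-enoate | C[C@H](CCO[Si](C)(C)C(C)(C)C)CC/C=C(/OCC1=C(C)CCCC1(C)C)C(=O)OC | intermediate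
11 | α-keto ester, methyl (3R,6S)-8-[(tert-butyldimethylsilyl)oxy]-6-methyl-2-oxo-3-[(1R)-1,3,3-trimethyl-2-methylidenecyclohexyl]octanoate | C[C@H](CCO[Si](C)(C)C(C)(C)C)CC[C@@H](C(=O)C(=O)OC)[C@@]1(C)CCCC(C)(C)C1=C | intermediate
12 | dibromoacrylate, methyl (3R,6S)-8-[(tert-butyldimethylsilyl)oxy]-2-(dibromomethylidene)-6-methyl-3-[(1R)-1,3,3-trimethyl-2-methylidenecyclohexyl]octanoate | C[C@H](CCO[Si](C)(C)C(C)(C)C)CC[C@@H](C(C(=O)OC)=C(Br)Br)[C@@]1(C)CCCC(C)(C)C1=C | intermediate
13 | bicyclic 7-bromide, methyl (1R,4aS,8aS)-3-bromo-1-[(3S)-5-[(tert-butyldimethylsilyl)oxy]-3-methylpentyl]-5,5,8a-trimethyl-1,4,4a,5,6,7,8,8a-octahydronaphthalene-2-carboxylate | C[C@H](CCO[Si](C)(C)C(C)(C)C)CC[C@H]1C(C(=O)OC)=C(Br)C[C@H]2C(C)(C)CCC[C@]12C | intermediate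
14 | methyl (1R,4aS,8aS)-1-[(3S)-5-[(tert-butyldimethylsilyl)oxy]-3-methylpentyl]-5,5,8a-trimethyl-1,4,4a,5,6,7,8,8a-octahydronaphthalene-2-carboxylate | C[C@H](CCO[Si](C)(C)C(C)(C)C)CC[C@H]1C(C(=O)OC)=CC[C@H]2C(C)(C)CCC[C@]12C | intermediate
15 | (1R,4aS,8aS)-1-[(3S)-5-[(tert-butyldimethylsilyl)oxy]-3-methylpentyl]-5,5,8a-trimethyl-1,4,4a,5,6,7,8,8a-octahydronaphthalene-2-carboxylic acid | C[C@H](CCO[Si](C)(C)C(C)(C)C)CC[C@H]1C(C(=O)O)=CC[C@H]2C(C)(C)CCC[C@]12C | intermediate
16 | hydroxy acid, (1R,4aS,8aS)-1-[(3S)-5-hydroxy-3-methylpentyl]-5,5,8a-trimethyl-1,4,4a,5,6,7,8,8a-octahydronaphthalene-2-carboxylic acid | C[C@H](CCO)CC[C@H]1C(C(=O)O)=CC[C@H]2C(C)(C)CCC[C@]12C | intermediate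
17 | (5S,9R,10S,13S)-15-formyloxylabd-7-en-17-oic acid | C[C@H](CCOC=O)CC[C@H]1C(C(=O)O)=CC[C@H]2C(C)(C)CCC[C@]12C | target

Total steps: 11. Longest linear sequence: 8 steps (for example 5 → 6 → 9 → 10 → 11 → 12 → 14 → 15 → 17).

Steps most likely to fail

Step 9. Hydrogen transfer from the silane to the C7 vinyl radical, or 1,5-hydrogen transfer to it from C1, C12 or C20, may outrun ring closure. Hydrogen delivery to the C5 radical may also be less face-selective than expected. The fallback sets out from 12 and comes back at 14, and it replaces the radical event by a polar and organometallic one.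
- Palladium-catalysed hydrogenolysis (Pd(PPh3)4, Bu3SnH, PhMe, rt) should remove the more accessible bromine, cis to the planar ester and trans to the bulky C9 substituent. This gives the (E)-monobromide F1, whose bromine is cis to C9.
- Hydroboration of C5=C6 with 9-BBN (THF, 60 °C) from the α face, opposite the axial methyls on C4 and C10, sets C5 by concerted syn addition and gives the B-alkyl-9-BBN adduct F2.
- An intramolecular B-alkyl Suzuki–Miyaura coupling (Pd(dppf)Cl2, AsPh3, Cs2CO3, DMF–THF–H2O, 50 °C, high dilution) then forms C6–C7 and gives 14.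

Step 7. The Lewis acid may ionise the allylic C6–O bond of the electron-rich tetrasubstituted allyl part, which would lead to loss of the concerted pathway, a formal 1,3-shift or elimination. The crowded substrate may also be poorly discriminated by the catalyst. The fallback sets out from 10 and comes back at 11, and it gives up catalyst control.
- The uncatalysed thermal Gosteli–Claisen rearrangement (PhMe, 100 °C) still fixes the C9/C10 relation through the chair.
- It should give 11 together with its C9,C10-bis-epimer F3.
- Because C13 is fixed, the two are diastereomers. They are separated by preparative HPLC and only 11 is carried on.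

Step 6. Reversible addition of the phosphonate anion may erode the kinetic preference, so the vinyl ether geometry is poorly controlled or the (Z)-isomer prevails. The fallback sets out from 9 and 4 and comes back at 11, and it moves control of C9 from alkene geometry to equilibration.
- The olefination is run for the (Z)-vinyl ether F4.
- F4 is rearranged with the same copper catalyst. The catalyst governs the face of the chelated C8=C9 bond and the chair places the allyl part as before, so C10 should come out correct and only C9 inverted, giving the C9 epimer of 11 F5.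
- DBU (CH2Cl2, rt) equilibrates the single enolisable centre C9. Compound 11 is separated from F5 by chromatography and F5 is recycled.

Further compounds
F1 | step 9 | methyl (2E,3R,6S)-2-(bromomethylidene)-8-[(tert-butyldimethylsilyl)oxy]-6-methyl-3-[(1R)-1,3,3-trimethyl-2-methylidenecyclohexyl]octanoate | C[C@H](CCO[Si](C)(C)C(C)(C)C)CC[C@@H](/C(C(=O)OC)=C\Br)[C@@]1(C)CCCC(C)(C)C1=C
F2 | step 9 | B-alkyl-9-BBN adduct of F1 at C6, with H on the α face of C5 | C[C@H](CCO[Si](C)(C)C(C)(C)C)CC[C@@H](/C(C(=O)OC)=C\Br)[C@@]1(C)CCCC(C)(C)[C@@H]1CB2C3CCCC2CCC3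
F3 | step 7 | methyl (3S,6S)-8-[(tert-butyldimethylsilyl)oxy]-6-methyl-2-oxo-3-[(1S)-1,3,3-trimethyl-2-methylidenecyclohexyl]octanoate | C[C@H](CCO[Si](C)(C)C(C)(C)C)CC[C@H](C(=O)C(=O)OC)[C@]1(C)CCCC(C)(C)C1=C
F4 | step 6 | methyl (2Z,6S)-8-[(tert-butyldimethylsilyl)oxy]-6-methyl-2-[(2,6,6-trimethylcyclohex-1-en-1-yl)methoxy]oct-2-enoate | C[C@H](CCO[Si](C)(C)C(C)(C)C)CC/C=C(\OCC1=C(C)CCCC1(C)C)C(=O)OC
F5 | step 6 | methyl (3S,6S)-8-[(tert-butyldimethylsilyl)oxy]-6-methyl-2-oxo-3-[(1R)-1,3,3-trimethyl-2-methylidenecyclohexyl]octanoate | C[C@H](CCO[Si](C)(C)C(C)(C)C)CC[C@H](C(=O)C(=O)OC)[C@@]1(C)CCCC(C)(C)C1=C
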